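**Plan**

- Retrosynthesis: the methyl ester and C7–OH are traced back to a δ-lactone (C7–O–CO), prenyl to allyl (C=C, cross-metathesis) and C5–OH to its ethyl ether. Ring B (the pyranone) is cut at O1–C2 (oxa-Michael) and C4–C4a (Friedel–Crafts), and ring A at C7–C8 and C4a–C8a into a siloxyalkyne and a cyclobutenone.
- Enabling feature: ring A (C4a, C5, C6, C7, C8, C8a) is a hexasubstituted phloroglucinol whose oxygens on C5, C7 and C8a alternate with carbon substituents on C4a, C6 and C8. A ketene carbonyl (C7), a cyclobutenone alkoxy group (C5) and an ynol-ether oxygen (C8a) deliver these three oxygens already differentiated, with C4a as the only C–H.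
- Forward order: auxiliary alkylation and ynolate chemistry give the alkyne, and allylketene plus ethoxyacetylene gives the cyclobutenone. Benzannulation closes ring A; the lactone ring follows on C7–O, then ring B (acylation at C4a, closure from C8a–OH); de-ethylation, allyl → prenyl and lactone methanolysis finish.
- Stereochemistry: the benzylic (S) centre comes from the (R)-benzyloxazolidinone alkylation and is carried unchanged. C2 (R) is set by (−)-quinine in the oxa-Michael closure, and C3 (S, cis to C2-methyl) by kinetic protonation of the resulting enol.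

Key step: step 6

Remark: ring-A carbons are numbered C4a, C5, C6, C7, C8, C8a as in the chromanone of the target, also in earlier intermediates.
Remark: the C6 side chain is carried as allyl and converted to prenyl late, because a prenyl group next to a phenolic oxygen would not survive the three acidic steps (7, 9, 11).
Assumption: (−)-quinine induces the 2R sense in the closure of 25, as it does for simpler o-tigloylphenols; if the sense were reversed on this substrate, quinidine would take its place.

**Route**

Step 1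
Reactants: 1 (R)-4-benzyl-2-oxazolidinone; 2 pentanoyl chloride
Product: 4 (R)-4-benzyl-3-pentanoyloxazolidin-2-one, via lithium oxazolidinide 3 (not isolated)
Conditions: n-BuLi, THF, −78 °C; then 2, −78 → 0 °C
Reagents that add atoms: none
Why: N-acylation of the lithiated oxazolidinone by an acid chloride is the standard preparation of an Evans imide and creates no stereocentre.

Step 2
Reactants: 4 (R)-4-benzyl-3-pentanoyloxazolidin-2-one; 5 tert-butyl bromoacetate
Product: 7 tert-butyl (3S)-3-{[(4R)-4-benzyl-2-oxo-1,3-oxazolidin-3-yl]carbonyl}hexanoate, via sodium enolate 6 (not isolated)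
Conditions: NaN(SiMe3)2, THF, −78 °C; then 5, −78 → −40 °C
Reagents that add atoms: none
Why: Evans asymmetric alkylation, in which the chelated (Z)-enolate 6 is alkylated by the activated bromide on the face away from the benzyl group, so that the (R)-auxiliary sets the (S)-configured carbon that later becomes the benzylic centre on C8.

Step 3
Reactants: 7 tert-butyl (3S)-3-{[(4R)-4-benzyl-2-oxo-1,3-oxazolidin-3-yl]carbonyl}hexanoate
Product: 8 4-tert-butyl 1-ethyl (2S)-2-propylbutanedioate
Conditions: EtOH, Ti(OEt)4 (0.3 equiv), 80 °C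
Reagents that add atoms: ethanol, CCO
Why: Titanate-catalysed transesterification cleaves the activated exocyclic imide carbonyl under neutral conditions, leaves the hindered tert-butyl ester and the epimerisable α-centre untouched, and returns auxiliary 1.

Step 4
Reactants: 8 4-tert-butyl 1-ethyl (2S)-2-propylbutanedioate
Product: 11 tert-butyl (3S)-3-propyl-5-[(triisopropylsilyl)oxy]pent-4-ynoate, via lithium dibromoenolate 9 (not isolated), via lithium ynolate 10 (not isolated)
Conditions: CH2Br2, lithium 2,2,6,6-tetramethylpiperidide, THF, −78 °C; n-BuLi, −78 → 0 °C; iPr3SiCl, −78 °C → rt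
Reagents that add atoms: dibromomethane, BrCBr; chlorotriisopropylsilane, CC(C)[Si](Cl)(C(C)C)C(C)C
Why: Kowalski ester homologation intercepted at the ynolate: LiCHBr2 adds only to the ethyl ester (the tert-butyl ester is too hindered) to give 9, bromine–lithium exchange at −78 °C and warming induce the 1,2-shift of the stereogenic carbon with retention to give 10, and the bulky silyl chloride silylates 10 on oxygen.

Step 5
Reactants: 12 pent-4-enoyl chloride; 13 ethoxyacetylene
Product: 15 (±)-4-allyl-3-ethoxycyclobut-2-en-1-one, via allylketene 14 (not isolated)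
Conditions: Et3N, Et2O–hexanes, rt, slow addition of 12 to excess 13
Reagents that add atoms: none
Why: Dehydrochlorination gives allylketene 14, which undergoes the known [2+2] ketene–ynol ether cycloaddition with the unsubstituted alkyne carbon bonding to the ketene carbonyl carbon, so that ethoxy ends on C3 and allyl on C4 of the cyclobutenone.

Step 6
Reactants: 11 tert-butyl (3S)-3-propyl-5-[(triisopropylsilyl)oxy]pent-4-ynoate; 15 (±)-4-allyl-3-ethoxycyclobut-2-en-1-one
Product: 20 tert-butyl (3S)-3-[3-allyl-4-ethoxy-2-hydroxy-6-(triisopropylsilyloxy)phenyl]hexanoate, via vinylketene 16 (not isolated), via vinylcyclobutenone 17 (not isolated), via dienylketene 18 (not isolated), via cyclohexadienone 19 (not isolated)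
Conditions: PhMe, 80 °C then 110 °C, 1.5 equiv of 15
Reagents that add atoms: none
Why: Danheiser benzannulation: on heating, 15 undergoes strain-releasing 4π electrocyclic opening to vinylketene 16, whose carbonyl carbon is attacked by the oxygen-remote carbon of siloxyalkyne 11 in a regiospecific [2+2] cycloaddition that forms C7–C8 and C4a–C8a and gives 17 as epimers that converge later. A second 4π opening gives dienylketene 18, and ring A is closed by thermal 6π electrocyclisation (C6–C7 bond) to cyclohexadienone 19, which tautomerises to the phenol because C6 still carries a hydrogen. The closest known reaction type is the thermal benzannulation of cyclobutenones with siloxyalkynes (α-branched ones included) to resorcinol monosilyl ethers; the 3-alkoxy cyclobutenone is the less usual partner and delivers the third oxygen. No stereocentre is formed, the stereogenic C4 of racemic 15 becomes the sp2 carbon C6, and the propargylic centre of 11 is a spectator under these neutral conditions. The selectivity required is regiochemical and is secured by the polarisation of the ynol ether, which places the side chain on C8 between the free C7–OH and the C8a silyl ether, leaves the C5 oxygen as its ethyl ether and makes C4a the only unsubstituted carbon.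

Step 7
Reactants: 20 tert-butyl (3S)-3-[3-allyl-4-ethoxy-2-hydroxy-6-(triisopropylsilyloxy)phenyl]hexanoate
Product: 22 (4S)-8-allyl-7-ethoxy-4-propyl-5-(triisopropylsilyloxy)chroman-2-one, via hydroxy acid 21 (not isolated)
Conditions: CF3CO2H, CH2Cl2, 0 °C → rt; then PhMe, 50 °C
Reagents that add atoms: none
Why: Acidolysis of the tert-butyl ester followed by acid-catalysed lactonisation onto C7–OH, the only free phenol beside the side chain while C8a–O is still silylated, gives a six-membered aryl lactone that masks both the C7 phenol and the carboxyl group; the aryl silyl ether and the allyl group tolerate the acid.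

Step 8
Reactants: 22 (4S)-8-allyl-7-ethoxy-4-propyl-5-(triisopropylsilyloxy)chroman-2-one
Product: 23 (4S)-8-allyl-7-ethoxy-5-hydroxy-4-propylchroman-2-one
Conditions: Bu4NF, AcOH, THF, 0 °C
Reagents that add atoms: none
Why: Fluoride-mediated cleavage of the aryl silyl ether, buffered with acetic acid so that no phenoxide opens or relocates the lactone, frees the C8a hydroxyl.

Step 9
Reactants: 23 (4S)-8-allyl-7-ethoxy-5-hydroxy-4-propylchroman-2-one; 24 (E)-2-methylbut-2-enoyl chloride (tigloyl chloride)
Product: 25 (4S)-8-allyl-7-ethoxy-5-hydroxy-6-[(2E)-2-methylbut-2-enoyl]-4-propylchroman-2-one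
Conditions: AlCl3, CH2Cl2–PhNO2, 0 °C → rt
Reagents that add atoms: none
Why: Friedel–Crafts acylation at C4a, the only unsubstituted ring carbon and one activated by the ortho C8a–OH and C5–OEt, with the Lewis acid held on the phenol oxygen directing the acylium ortho; the low temperature is chosen to spare the ethyl ether, the allyl group and the (E)-enone, and the lactone is inert.

Step 10
Reactants: 25 (4S)-8-allyl-7-ethoxy-5-hydroxy-6-[(2E)-2-methylbut-2-enoyl]-4-propylchroman-2-one
Product: 27 (2R,3S,10S)-6-allyl-5-ethoxy-2,3-dimethyl-10-propyl-2,3,9,10-tetrahydro-4H,8H-pyrano[2,3-h]chromene-4,8-dione, via enol 26 (not isolated)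
Conditions: (−)-quinine (0.2 equiv), PhCl, 10 °C
Reagents that add atoms: none
Why: Cinchona-alkaloid-catalysed intramolecular oxa-Michael addition (6-endo-trig), a reaction established for o-tigloylphenols, in which the chiral base delivers the C8a oxygen to one face of the enone to set C2 (R) and protonation of enol 26 anti to the C2 methyl gives the kinetic cis isomer (C3 S); the ethyl ether on C5 ensures that only C8a–OH can close, and the catalyst rather than the remote C10 centre controls the face.

Step 11
Reactants: 27 (2R,3S,10S)-6-allyl-5-ethoxy-2,3-dimethyl-10-propyl-2,3,9,10-tetrahydro-4H,8H-pyrano[2,3-h]chromene-4,8-dione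
Product: 28 (2R,3S,10S)-6-allyl-5-hydroxy-2,3-dimethyl-10-propyl-2,3,9,10-tetrahydro-4H,8H-pyrano[2,3-h]chromene-4,8-dione
Conditions: BCl3, CH2Cl2, −78 → 0 °C; aqueous work-up
Reagents that add atoms: none
Why: Chelation-assisted dealkylation of the aryl ether peri to the C4 carbonyl by BCl3 removes only the C5 ethyl group, the ring oxygen O1 and the lactone not being placed to chelate, and the base-free low-temperature conditions should leave the cis-2,3 relationship and the allyl group intact.

Step 12
Reactants: 28 (2R,3S,10S)-6-allyl-5-hydroxy-2,3-dimethyl-10-propyl-2,3,9,10-tetrahydro-4H,8H-pyrano[2,3-h]chromene-4,8-dione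
Product: 29 (2R,3S,10S)-5-hydroxy-2,3-dimethyl-6-(3-methylbut-2-enyl)-10-propyl-2,3,9,10-tetrahydro-4H,8H-pyrano[2,3-h]chromene-4,8-dione
Conditions: 2-methyl-2-butene (large excess), second-generation Grubbs catalyst (H2IMes)(PCy3)Cl2Ru=CHPh (5 mol%), CH2Cl2, 40 °C
Reagents that add atoms: 2-methyl-2-butene, CC=C(C)C
Why: Olefin cross-metathesis of the terminal allyl group with 2-methyl-2-butene is the standard neutral conversion of allyl into prenyl, tolerates free phenols, ketones and lactones, and touches no stereocentre.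

Step 13
Reactants: 29 (2R,3S,10S)-5-hydroxy-2,3-dimethyl-6-(3-methylbut-2-enyl)-10-propyl-2,3,9,10-tetrahydro-4H,8H-pyrano[2,3-h]chromene-4,8-dione
Product: 30 methyl (3S)-3-[(2R,3S)-5,7-dihydroxy-2,3-dimethyl-6-(3-methylbut-2-enyl)-4-oxochroman-8-yl]hexanoate (CNP0068017.4)
Conditions: NaOMe (2.2 equiv), MeOH–THF, −20 → 0 °C; then AcOH
Reagents that add atoms: sodium methoxide, C[O-].[Na+]; methanol, CO
Why: Base-mediated methanolysis (transesterification) of the aryl δ-lactone releases the methyl ester and the C7 phenol in one operation, and because the chelated C5–OH is deprotonated first the C4 ketone becomes a vinylogous carboxylate whose C3–H is not removed, so the cis-2,3 arrangement should survive until the cold acetic acid quench.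

**Compound list**

1 | (R)-4-benzyl-2-oxazolidinone | O=C1N[C@H](Cc2ccccc2)CO1 | starting material
2 | pentanoyl chloride | CCCCC(=O)Cl | starting material
3 | lithium oxazolidinide (lithium salt of 1, formed in the flask) | O=C1[N-][C@H](Cc2ccccc2)CO1.[Li+] | intermediate
4 | (R)-4-benzyl-3-pentanoyloxazolidin-2-one | CCCCC(=O)N1[C@H](Cc2ccccc2)COC1=O | intermediate
5 | tert-butyl bromoacetate | CC(C)(C)OC(=O)CBr | starting material
6 | sodium (Z)-enolate of 4 (formed in the flask) | CCC/C=C(\[O-])N1[C@H](Cc2ccccc2)COC1=O.[Na+] | intermediate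
7 | tert-butyl (3S)-3-{[(4R)-4-benzyl-2-oxo-1,3-oxazolidin-3-yl]carbonyl}hexanoate | CCC[C@@H](CC(=O)OC(C)(C)C)C(=O)N1[C@H](Cc2ccccc2)COC1=O | intermediate
8 | 4-tert-butyl 1-ethyl (2S)-2-propylbutanedioate | CCC[C@@H](CC(=O)OC(C)(C)C)C(=O)OCC | intermediate
9 | lithium enolate of tert-butyl (3S)-5,5-dibromo-4-oxo-3-propylpentanoate (formed in the flask) | CCC[C@@H](CC(=O)OC(C)(C)C)C([O-])=C(Br)Br.[Li+] | intermediate
10 | lithium (3S)-5-tert-butoxy-5-oxo-3-propylpent-1-yn-1-olate (ynolate, formed in the flask) | CCC[C@@H](CC(=O)OC(C)(C)C)C#C[O-].[Li+] | intermediate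
11 | tert-butyl (3S)-3-propyl-5-[(triisopropylsilyl)oxy]pent-4-ynoate | CCC[C@@H](CC(=O)OC(C)(C)C)C#CO[Si](C(C)C)(C(C)C)C(C)C | intermediate
12 | pent-4-enoyl chloride | C=CCCC(=O)Cl | starting material
13 | ethoxyacetylene | CCOC#C | starting material
14 | allylketene (penta-1,4-dien-1-one, formed in the flask) | C=CCC=C=O | intermediate
15 | (±)-4-allyl-3-ethoxycyclobut-2-en-1-one | CCOC1=CC(=O)C1CC=C | intermediate
16 | (3Z)-3-ethoxyhepta-1,3,6-trien-1-one (vinylketene, formed in the flask) | O=C=C/C(OCC)=C/CC=C | intermediate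
17 | tert-butyl (3S)-3-{3-[(1Z)-1-ethoxypenta-1,4-dien-1-yl]-4-oxo-2-[(triisopropylsilyl)oxy]cyclobut-1-en-1-yl}hexanoate (ring epimers, formed in the flask) | CCC[C@@H](CC(=O)OC(C)(C)C)C1=C(O[Si](C(C)C)(C(C)C)C(C)C)C(/C(OCC)=C/CC=C)C1=O | intermediate
18 | dienylketene O=C=C(R)–C(OSiiPr3)=CH–C(OEt)=CH–CH2CH=CH2 with R = (S)-CH(Pr)CH2CO2tBu (formed in the flask) | CCC[C@@H](CC(=O)OC(C)(C)C)C(=C=O)/C(O[Si](C(C)C)(C(C)C)C(C)C)=C\C(OCC)=C\CC=C | intermediate
19 | tert-butyl (3S)-3-[5-allyl-4-ethoxy-6-oxo-2-(triisopropylsilyloxy)cyclohexa-1,3-dien-1-yl]hexanoate (formed in the flask) | CCC[C@@H](CC(=O)OC(C)(C)C)C1=C(O[Si](C(C)C)(C(C)C)C(C)C)C=C(OCC)C(CC=C)C1=O | intermediate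
20 | tert-butyl (3S)-3-[3-allyl-4-ethoxy-2-hydroxy-6-(triisopropylsilyloxy)phenyl]hexanoate | CCC[C@@H](CC(=O)OC(C)(C)C)c1c(O)c(CC=C)c(OCC)cc1O[Si](C(C)C)(C(C)C)C(C)C | intermediate
21 | (3S)-3-[3-allyl-4-ethoxy-2-hydroxy-6-(triisopropylsilyloxy)phenyl]hexanoic acid (formed in the flask) | CCC[C@@H](CC(=O)O)c1c(O)c(CC=C)c(OCC)cc1O[Si](C(C)C)(C(C)C)C(C)C | intermediate
22 | (4S)-8-allyl-7-ethoxy-4-propyl-5-(triisopropylsilyloxy)chroman-2-one | CCC[C@H]1CC(=O)Oc2c(CC=C)c(OCC)cc(O[Si](C(C)C)(C(C)C)C(C)C)c21 | intermediate
23 | (4S)-8-allyl-7-ethoxy-5-hydroxy-4-propylchroman-2-one | CCC[C@H]1CC(=O)Oc2c(CC=C)c(OCC)cc(O)c21 | intermediate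
24 | (E)-2-methylbut-2-enoyl chloride (tigloyl chloride) | C/C=C(\C)C(=O)Cl | starting material
25 | (4S)-8-allyl-7-ethoxy-5-hydroxy-6-[(2E)-2-methylbut-2-enoyl]-4-propylchroman-2-one | CCC[C@H]1CC(=O)Oc2c(CC=C)c(OCC)c(C(=O)/C(C)=C/C)c(O)c21 | intermediate
26 | (2R,10S)-6-allyl-5-ethoxy-4-hydroxy-2,3-dimethyl-10-propyl-9,10-dihydro-2H,8H-pyrano[2,3-h]chromen-8-one (C3=C4 enol of 27, formed in the flask) | CCC[C@H]1CC(=O)Oc2c(CC=C)c(OCC)c3c(c21)O[C@H](C)C(C)=C3O | intermediate
27 | (2R,3S,10S)-6-allyl-5-ethoxy-2,3-dimethyl-10-propyl-2,3,9,10-tetrahydro-4H,8H-pyrano[2,3-h]chromene-4,8-dione (cis-chromanone on C4a/C8a–O, δ-lactone on C7–O/C8) | CCC[C@H]1CC(=O)Oc2c(CC=C)c(OCC)c3c(c21)O[C@H](C)[C@H](C)C3=O | intermediate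
28 | (2R,3S,10S)-6-allyl-5-hydroxy-2,3-dimethyl-10-propyl-2,3,9,10-tetrahydro-4H,8H-pyrano[2,3-h]chromene-4,8-dione | CCC[C@H]1CC(=O)Oc2c(CC=C)c(O)c3c(c21)O[C@H](C)[C@H](C)C3=O | intermediate
29 | (2R,3S,10S)-5-hydroxy-2,3-dimethyl-6-(3-methylbut-2-enyl)-10-propyl-2,3,9,10-tetrahydro-4H,8H-pyrano[2,3-h]chromene-4,8-dione | CCC[C@H]1CC(=O)Oc2c(CC=C(C)C)c(O)c3c(c21)O[C@H](C)[C@H](C)C3=O | intermediate
30 | methyl (3S)-3-[(2R,3S)-5,7-dihydroxy-2,3-dimethyl-6-(3-methylbut-2-enyl)-4-oxochroman-8-yl]hexanoate | CCC[C@@H](CC(=O)OC)c1c(O)c(CC=C(C)C)c(O)c2c1O[C@H](C)[C@H](C)C2=O | target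

**Summary**

Total step count: 13. Longest linear sequence: 12 steps (steps 1–4 and 6–13); step 5 is the one-step side branch to the cyclobutenone.

Steps most likely to fail:

1. Step 6 (benzannulation). The donor-substituted vinylketene may oligomerise, or be captured by the phenolic product, faster than the hindered α-branched siloxyalkyne intercepts it. Prolonged heating may also cause oxygen-to-carbon silyl migration in the alkyne.
   Fallback: generate the same vinylketene at room temperature by 1,4-dehydrochlorination instead of thermal ring opening. It sets out from alkyne 11. Commercial ethyl 3-oxohept-6-enoate F1 is converted with HC(OEt)3 and catalytic H2SO4 in EtOH into ethyl (2E)-3-ethoxyhepta-2,6-dienoate F2. Saponification (KOH, aqueous EtOH, then careful acidification at 0 °C) gives (2E)-3-ethoxyhepta-2,6-dienoic acid F3. Oxalyl chloride with catalytic DMF gives (2E)-3-ethoxyhepta-2,6-dienoyl chloride F4. Slow addition of F4 to 11 and Et3N in CH2Cl2 at 0 °C → rt removes a γ-proton to give vinylketene 16, which is trapped in the [2+2] step as 17. Brief warming to 60–80 °C then takes 17 through 18 and 19 to phenol 20, where the route is rejoined.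

2. Step 4 (ynolate formation and silylation). Butyllithium may add to the tert-butyl ester or enolise it during the exchange and warming, and the ynolate may be silylated on carbon.
   Fallback: reach the ynolate by oxidising an acetylide instead of homologating an ester. It sets out from imide 7. LiBH4 (THF, 0 °C) gives tert-butyl (3S)-3-(hydroxymethyl)hexanoate F5 with recovery of 1. Dess–Martin periodinane gives tert-butyl (3S)-3-formylhexanoate F6. CBr4/PPh3 (Corey–Fuchs olefination) gives tert-butyl (3S)-3-(2,2-dibromovinyl)hexanoate F7. Bu4NF·3H2O in DMF eliminates HBr to give tert-butyl (3S)-3-(bromoethynyl)hexanoate F8. Bromine–lithium exchange with t-BuLi at −100 °C, which is faster than any reaction at the ester, gives the lithium acetylide of tert-butyl (3S)-3-ethynylhexanoate F9. Oxidation with t-BuOOLi (−78 → 0 °C) gives ynolate 10, and iPr3SiOTf gives 11, where the route is rejoined.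

3. Step 9 (Friedel–Crafts tigloylation). The Lewis acid may close the o-hydroxyaryl enone to racemic chromanone before the chiral catalyst is applied; HCl may add to the enone or the allyl group, and the C5 ethyl group may be lost.
   Fallback: build the enone from an aldehyde instead of by acylation. It sets out from phenol 23. Rieche formylation (Cl2CHOMe, TiCl4, CH2Cl2, −20 °C) at the only free position gives (4S)-8-allyl-7-ethoxy-5-hydroxy-2-oxo-4-propylchroman-6-carbaldehyde F10. Nozaki–Hiyama–Kishi addition of (E)-2-bromobut-2-ene (CrCl2, catalytic NiCl2, DMF, rt) gives (4S)-8-allyl-7-ethoxy-5-hydroxy-6-[(2E)-1-hydroxy-2-methylbut-2-enyl]-4-propylchroman-2-one F11 as carbinol epimers. MnO2 in CH2Cl2 oxidises the benzylic allylic alcohol to tigloyl ketone 25, where the route is rejoined.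

**Further compounds**

F1 | step 6 | ethyl 3-oxohept-6-enoate | CCOC(=O)CC(=O)CCC=C
F2 | step 6 | ethyl (2E)-3-ethoxyhepta-2,6-dienoate | CCOC(=O)/C=C(\CCC=C)OCC
F3 | step 6 | (2E)-3-ethoxyhepta-2,6-dienoic acid | OC(=O)/C=C(\CCC=C)OCC
F4 | step 6 | (2E)-3-ethoxyhepta-2,6-dienoyl chloride | ClC(=O)/C=C(\CCC=C)OCC
F5 | step 4 | tert-butyl (3S)-3-(hydroxymethyl)hexanoate | CCC[C@@H](CC(=O)OC(C)(C)C)CO
F6 | step 4 | tert-butyl (3S)-3-formylhexanoate | CCC[C@@H](CC(=O)OC(C)(C)C)C=O
F7 | step 4 | tert-butyl (3S)-3-(2,2-dibromovinyl)hexanoate | CCC[C@@H](CC(=O)OC(C)(C)C)C=C(Br)Br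
F8 | step 4 | tert-butyl (3S)-3-(bromoethynyl)hexanoate | CCC[C@@H](CC(=O)OC(C)(C)C)C#CBr
F9 | step 4 | lithium acetylide of tert-butyl (3S)-3-ethynylhexanoate | CCC[C@@H](CC(=O)OC(C)(C)C)C#C[Li]
F10 | step 9 | (4S)-8-allyl-7-ethoxy-5-hydroxy-2-oxo-4-propylchroman-6-carbaldehyde | CCC[C@H]1CC(=O)Oc2c(CC=C)c(OCC)c(C=O)c(O)c21
F11 | step 9 | (4S)-8-allyl-7-ethoxy-5-hydroxy-6-[(2E)-1-hydroxy-2-methylbut-2-enyl]-4-propylchroman-2-one (carbinol epimers) | CCC[C@H]1CC(=O)Oc2c(CC=C)c(OCC)c(C(O)/C(C)=C/C)c(O)c21
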